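**Retrosynthetic overview**
1. Ester C15–O bond: 17‑O‑TBS‑protected ent‑labda‑7,13E‑diene‑15,17‑diol 16 plus ω‑silyloxy C30 acid 23 (C15 + C15 Cu‑catalysed Grignard coupling, both halves from ω‑pentadecalactone).
2. (E)‑C13(Me)=C14–C15H2OH from terminal alkyne 13 by Zr‑catalysed methylalumination and formaldehyde trapping, so no HWE and no E/Z mixture.
3. Δ7/C17–OH from isomerisation of the 8,17‑epoxide, from the exocyclic alkene, from tertiary 8‑ol 8; the alkyne from Ohira–Bestmann homologation of the lactol of δ‑lactone 5.
4. Key step: catalytic enantioselective proton‑initiated bicyclisation of achiral (4E,8E)‑farnesylacetic acid 4 to ent‑ambreinolide 5, setting C5, C9 and C10 at once (no chiral‑pool labdane, no Wieland–Miescher ketone).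
5. Ring order: ring A, then ring B, then a temporary δ‑lactone ring, all in the one cascade of step 2; the lactone is unzipped later.

Assumptions: the acyl chain is read as 30‑hydroxytriacontanoyl (29 carbons after the ester C=O); the target is the ent‑labdane (5R,9S,10R), antipodal to the sclareolide series; metal salts of a product that are only protonated on work‑up are not numbered separately.

**Route**

Step 1
Reactants: 1 (2E,6E)-farnesyl bromide; 2 acetic acid
Product: 4 (4E,8E)-farnesylacetic acid, via dilithium acetate 3 (not isolated)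
Conditions: 2, LDA (2.2 equiv), THF/DMPU, 0 → 40 °C; then 1, 0 °C → rt; aq. HCl
Reagents that add atoms: none
Why: SN2 alkylation of the acetic acid dianion (Creger‑type enediolate alkylation) at the primary allylic bromide adds C12–C13 as CH2CO2H and leaves both E‑alkenes untouched.

Step 2
Reactants: 4 (4E,8E)-farnesylacetic acid
Product: 5 ent-ambreinolide
Conditions: confined chiral IDPi Brønsted acid (enantiomer selected for the 5R,10R series, 3 mol %), (CF3)3COH, −20 → 0 °C; recrystallise (hexane) to ≥99% ee
Reagents that add atoms: none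
Why: Proposed new method: catalytic enantioselective proton‑initiated polyene bicyclisation terminated by a carboxylic acid to a δ‑lactone; the confined chiral acid protonates one enantiotopic face of the terminal isopropylidene of the chair–chair pre‑folded (E,E)‑triene, and the concerted anti additions (Stork–Eschenmoser) turn the two E‑alkenes into the trans ring fusion (C5, C10), the equatorial C9 side arm and the equatorial C8–O bond in one step, the absolute sense being fixed by the catalyst enantiomer; the closest known reaction types are the IDPi‑catalysed cyclisation of homofarnesol to ambrox‑type ethers, the chiral LBA‑mediated cyclisation of homofarnesic acid to the γ‑lactone, and the classical racemic acid cyclisation of farnesylacetic acid to ambreinolide.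

Step 3
Reactants: 5 ent-ambreinolide
Product: 6 (5R,8S,9S,10R)-8,13-epoxy-14,15,16-trinorlabdan-13-ol (lactol)
Conditions: DIBAL-H (1.1 equiv), CH2Cl2, −78 °C; aq. Rochelle salt
Reagents that add atoms: none
Why: Partial reduction of the lactone with DIBAL‑H stops at the aluminium hemiacetal at −78 °C and gives the lactol on work‑up; no stereocentre is touched.

Step 4
Reactants: 6 lactol
Product: 8 (5R,8S,9S,10R)-15,16-dinorlabd-13-yn-8-ol, via hydroxy aldehyde 7 (not isolated)
Conditions: Ohira–Bestmann reagent (2 equiv), K2CO3, MeOH, rt → 40 °C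
Reagents that add atoms: Ohira–Bestmann reagent, dimethyl (1-diazo-2-oxopropyl)phosphonate, CC(=O)C(=[N+]=[N-])P(=O)(OC)OC
Why: Seyferth–Gilbert homologation (Ohira–Bestmann variant) of the ring‑opened aldehyde tautomer gives the terminal alkyne (C13≡C14) through a diazoalkene and a 1,2‑H shift of the alkylidene carbene; the tertiary C8–OH is a spectator.

Step 5
Reactants: 8 hydroxy alkyne
Product: 10 (5R,9R,10R)-15,16-dinorlabd-8(17)-en-13-yne, via tertiary chlorosulfite 9 (not isolated)
Conditions: SOCl2, Et3N, CH2Cl2, −90 → −78 °C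
Reagents that add atoms: none
Why: E2 elimination of the tertiary chlorosulfite: the equatorial C8–O bond has no anti‑periplanar ring C–H, so the base takes a proton from the freely rotating axial C17 methyl and gives mainly the exocyclic (Hofmann) alkene, as is known for equatorial 8‑ols of the drimane/labdane series.

Step 6
Reactants: 10 exocyclic alkene
Product: 11 (5R,8S,9S,10R)-8,17-epoxy-15,16-dinorlabd-13-yne
Conditions: mCPBA, CH2Cl2, 0 °C
Reagents that add atoms: mCPBA (3-chloroperoxybenzoic acid), OOC(=O)c1cccc(Cl)c1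
Why: Prilezhaev epoxidation of the 1,1‑disubstituted alkene (the terminal alkyne is inert) from the face anti to the axial C10 methyl; the C8 configuration is erased in the next step.

Step 7
Reactants: 11 spiro-epoxide
Product: 12 (5R,9S,10R)-15,16-dinorlabd-7-en-13-yn-17-ol
Conditions: Et2Al–TMP (4 equiv, from Et2AlCl + LiTMP), toluene, 0 °C → rt; aq. Rochelle salt
Reagents that add atoms: none
Why: Base‑promoted epoxide‑to‑allylic‑alcohol isomerisation (Yamamoto–Nozaki aluminium amide conditions): the Al‑bound amide removes the accessible syn β‑H of the C7 methylene, not the hindered C9 methine, giving the Δ7 primary allylic alcohol; excess reagent covers the acidic alkyne C–H.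

Step 8
Reactants: 12 allylic alcohol
Product: 13 tert-butyldimethylsilyl ether of 12
Conditions: TBSCl, imidazole, DMF, rt
Reagents that add atoms: TBSCl (tert-butyldimethylsilyl chloride), CC(C)(C)[Si](C)(C)Cl
Why: Standard silylation of the primary allylic alcohol masks C17–OH so that C15–OH is the only free hydroxyl at the esterification.

Step 9
Reactants: 13 silyl ether alkyne
Product: 16 (5R,9S,10R,13E)-17-(tert-butyldimethylsilyloxy)labda-7,13-dien-15-ol, via alkenylalane 14 (not isolated), via lithium alkenylaluminate 15 (not isolated)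
Conditions: Me3Al (2.5 equiv), Cp2ZrCl2 (0.25 equiv), CH2Cl2, 0 °C → rt; then n-BuLi, THF/hexane, −78 °C; (CH2O)n, −78 °C → rt; aq. Rochelle salt
Reagents that add atoms: trimethylaluminium, C[Al](C)C; formaldehyde (as paraformaldehyde), C=O
Why: Negishi Zr‑catalysed carboalumination adds Me and Al syn with Al at the terminal carbon, and the ate complex is hydroxymethylated by formaldehyde with retention, so the 13E‑trisubstituted allylic alcohol is formed with >98% E.

Step 10
Reactants: 17 ω-pentadecalactone
Product: 18 15-bromopentadecanoic acid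
Conditions: 33% HBr in AcOH, H2SO4 (cat.), 80 °C
Reagents that add atoms: hydrogen bromide, Br
Why: Acid‑mediated ring opening of the macrolactone: bromide displaces the protonated alkyl–oxygen terminus (SN2) to give the ω‑bromo acid.

Step 11
Reactants: 18 15-bromopentadecanoic acid
Product: 19 15-bromopentadecan-1-ol
Conditions: BH3·SMe2, THF, 0 °C → rt; aq. work-up
Reagents that add atoms: none
Why: Borane reduces the carboxylic acid chemoselectively and leaves the primary alkyl bromide intact.

Step 12
Reactants: 19 15-bromopentadecan-1-ol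
Product: 20 (15-bromopentadecyloxy)(tert-butyl)dimethylsilane
Conditions: TBSCl, imidazole, CH2Cl2, rt
Reagents that add atoms: TBSCl (tert-butyldimethylsilyl chloride), CC(C)(C)[Si](C)(C)Cl
Why: Silylation protects the ω‑hydroxyl for Grignard formation and for the later esterification.

Step 13
Reactants: 20 silyl ether bromide; 18 15-bromopentadecanoic acid
Product: 23 30-(tert-butyldimethylsilyloxy)triacontanoic acid, via Grignard reagent 21 (not isolated), via magnesium carboxylate 22 (not isolated)
Conditions: 20, Mg, THF, 45 °C; 18, MeMgCl (1.0 equiv), THF, −20 °C; combine, Li2CuCl4 (3 mol %), −20 °C → rt; cold dilute HCl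
Reagents that add atoms: none
Why: Kochi‑type copper‑catalysed sp3–sp3 cross‑coupling of the alkyl Grignard reagent with the primary bromide joins C15 to C15, the acid being masked as its unreactive magnesium carboxylate.

Step 14
Reactants: 16 C15 allylic alcohol; 23 silyloxy C30 acid
Product: 25 bis-TBS ester, via O-acylisourea 24 (not isolated)
Conditions: DIC, DMAP (cat.), CH2Cl2/THF, rt → 35 °C
Reagents that add atoms: none
Why: Steglich esterification (carbodiimide/DMAP acyl transfer) acylates the only free hydroxyl, C15–OH, under neutral conditions that do not isomerise the allylic system.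

Step 15
Reactants: 25 bis-TBS ester
Product: 26 target CNP0329077.1
Conditions: HF·pyridine, THF/pyridine, 0 °C → rt
Reagents that add atoms: none
Why: Fluoride‑mediated desilylation removes both primary TBS ethers, while the allylic ester and both trisubstituted alkenes are stable to buffered HF·pyridine.

**Compound list**
1 | (2E,6E)-farnesyl bromide [(2E,6E)-1-bromo-3,7,11-trimethyldodeca-2,6,10-triene] | CC(C)=CCC/C(C)=C/CC/C(C)=C/CBr | starting material
2 | acetic acid | CC(=O)O | starting material
3 | dilithium ethene-1,1-diolate (acetic acid dianion) | C=C(O[Li])O[Li] | intermediate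
4 | (4E,8E)-5,9,13-trimethyltetradeca-4,8,12-trienoic acid (farnesylacetic acid) | CC(C)=CCC/C(C)=C/CC/C(C)=C/CCC(=O)O | intermediate
5 | ent-ambreinolide, (5R,8S,9S,10R)-14,15,16-trinorlabdan-13,8-olide [(4aS,6aR,10aR,10bS)-4a,7,7,10a-tetramethyldodecahydrobenzo[f]chromen-3-one]; trans-decalin, lactone O equatorial on C8, C17 methyl axial | O=C1CC[C@@H]2[C@@](C)(O1)CC[C@@H]3C(C)(C)CCC[C@@]23C | intermediate
6 | (5R,8S,9S,10R)-8,13-epoxy-14,15,16-trinorlabdan-13-ol (lactol, anomeric mixture) | OC1CC[C@@H]2[C@@](C)(O1)CC[C@@H]3C(C)(C)CCC[C@@]23C | intermediate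
7 | (5R,8S,9S,10R)-8-hydroxy-14,15,16-trinorlabdan-13-al (open form of 6) | O=CCC[C@@H]1[C@@](C)(O)CC[C@@H]2C(C)(C)CCC[C@@]12C | intermediate
8 | (5R,8S,9S,10R)-15,16-dinorlabd-13-yn-8-ol [(1S,2S,4aR,8aR)-1-(but-3-yn-1-yl)-2,5,5,8a-tetramethyldecahydronaphthalen-2-ol] | C#CCC[C@@H]1[C@@](C)(O)CC[C@@H]2C(C)(C)CCC[C@@]12C | intermediate
9 | C8 chlorosulfite of 8 | C#CCC[C@@H]1[C@@](C)(OS(=O)Cl)CC[C@@H]2C(C)(C)CCC[C@@]12C | intermediate
10 | (5R,9R,10R)-15,16-dinorlabd-8(17)-en-13-yne (exocyclic methylene) | C#CCC[C@@H]1C(=C)CC[C@@H]2C(C)(C)CCC[C@@]12C | intermediate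
11 | (5R,8S,9S,10R)-8,17-epoxy-15,16-dinorlabd-13-yne (epoxide O equatorial, anti to the C10 methyl) | C#CCC[C@@H]1[C@@]3(OC3)CC[C@@H]2C(C)(C)CCC[C@@]12C | intermediate
12 | (5R,9S,10R)-15,16-dinorlabd-7-en-13-yn-17-ol | C#CCC[C@@H]1C(CO)=CC[C@@H]2C(C)(C)CCC[C@@]12C | intermediate
13 | (5R,9S,10R)-17-(tert-butyldimethylsilyloxy)-15,16-dinorlabd-7-en-13-yne | C#CCC[C@@H]1C(CO[Si](C)(C)C(C)(C)C)=CC[C@@H]2C(C)(C)CCC[C@@]12C | intermediate
14 | (13E)-alkenyl dimethylalane from 13 (Al on C14, new methyl on C13, syn) | C/C(=C\[Al](C)C)CC[C@@H]1C(CO[Si](C)(C)C(C)(C)C)=CC[C@@H]2C(C)(C)CCC[C@@]12C | intermediate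
15 | lithium (13E)-alkenyl(butyl)dimethylaluminate from 14 | C/C(=C\[Al-](C)(C)CCCC)CC[C@@H]1C(CO[Si](C)(C)C(C)(C)C)=CC[C@@H]2C(C)(C)CCC[C@@]12C.[Li+] | intermediate
16 | (5R,9S,10R,13E)-17-(tert-butyldimethylsilyloxy)labda-7,13-dien-15-ol | C/C(=C\CO)CC[C@@H]1C(CO[Si](C)(C)C(C)(C)C)=CC[C@@H]2C(C)(C)CCC[C@@]12C | intermediate
17 | ω-pentadecalactone (oxacyclohexadecan-2-one) | O=C1CCCCCCCCCCCCCCO1 | starting material
18 | 15-bromopentadecanoic acid | OC(=O)CCCCCCCCCCCCCCBr | intermediate
19 | 15-bromopentadecan-1-ol | OCCCCCCCCCCCCCCCBr | intermediate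
20 | (15-bromopentadecyloxy)(tert-butyl)dimethylsilane | CC(C)(C)[Si](C)(C)OCCCCCCCCCCCCCCCBr | intermediate
21 | [15-(tert-butyldimethylsilyloxy)pentadecyl]magnesium bromide | CC(C)(C)[Si](C)(C)OCCCCCCCCCCCCCCC[Mg]Br | intermediate
22 | chloromagnesium 15-bromopentadecanoate | BrCCCCCCCCCCCCCCC(=O)O[Mg]Cl | intermediate
23 | 30-(tert-butyldimethylsilyloxy)triacontanoic acid | CC(C)(C)[Si](C)(C)OCCCCCCCCCCCCCCCCCCCCCCCCCCCCCC(=O)O | intermediate
24 | O-acylisourea of 23 with N,N'-diisopropylcarbodiimide | CC(C)N=C(NC(C)C)OC(=O)CCCCCCCCCCCCCCCCCCCCCCCCCCCCCO[Si](C)(C)C(C)(C)C | intermediate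
25 | (5R,9S,10R,13E)-17-(tert-butyldimethylsilyloxy)labda-7,13-dien-15-yl 30-(tert-butyldimethylsilyloxy)triacontanoate | C/C(=C\COC(=O)CCCCCCCCCCCCCCCCCCCCCCCCCCCCCO[Si](C)(C)C(C)(C)C)CC[C@@H]1C(CO[Si](C)(C)C(C)(C)C)=CC[C@@H]2C(C)(C)CCC[C@@]12C | intermediate
26 | (5R,9S,10R,13E)-17-hydroxylabda-7,13-dien-15-yl 30-hydroxytriacontanoate (ent-labdane; CNP0329077.1) | C/C(=C\COC(=O)CCCCCCCCCCCCCCCCCCCCCCCCCCCCCO)CC[C@@H]1C(CO)=CC[C@@H]2C(C)(C)CCC[C@@]12C | target

**Step count and risks**

Total: 15 steps. Longest linear sequence: 11 steps (steps 1–9, 14, 15, from farnesyl bromide); the acid arm is steps 10–13.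

Three steps most likely to fail:

Step 2 (asymmetric bicyclisation). The δ‑lactone termination is untested with a chiral acid; ee or closure of the second ring may be poor. Fallback, setting out from 4 and returning at 5: give up catalyst control and cyclise 4 with an achiral superacid (FSO3H or ClSO3H, 2‑nitropropane, −78 °C). This gives the trans‑fused lactone as a racemate, that is 5 together with its mirror image (+)-ambreinolide F1. The enantiomers are separated by preparative chiral SFC, and resolved 5 re‑enters the route at step 3.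

Step 5 (regioselective dehydration). Exo/endo mixtures are possible. Fallback, setting out from 8 and returning at 12: stop aiming for the exocyclic alkene. Dehydrate 8 under E1 conditions (cat. p‑TsOH, toluene, 70 °C, short contact time) to the endocyclic Zaitsev isomer (5R,9R,10R)-15,16-dinorlabd-7-en-13-yne F2. Then oxidise its C17 methyl directly by allylic oxidation with SeO2 (cat.)/t‑BuOOH (ene reaction then [2,3] shift at the only CH3 on the more substituted alkene carbon). This gives 12 and makes steps 6 and 7 unnecessary; Δ7 by‑product from step 5 can be salvaged the same way.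

Step 7 (epoxide to allylic alcohol). Risks are H9 abstraction giving the Δ8(9) isomer, amide addition to the epoxide, and alkynylalane side reactions. Fallback, setting out from 10 and returning at 12: leave out the epoxide. SeO2/t‑BuOOH on 10 gives the secondary allylic alcohol (5R,7S,9S,10R)-7-hydroxy-15,16-dinorlabd-8(17)-en-13-yne F3 (ene reaction at C7–H, then [2,3] shift, axial OH). A Re(VII)‑catalysed 1,3‑transposition of the allylic alcohol (O3ReOSiPh3 or Re2O7, Et2O, 0 °C) then moves the hydroxyl to C17 and the double bond into the ring, giving 12; the C7 stereocentre of F3 is lost in that step.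

**Further compounds**
F1 | step 2 | (+)-ambreinolide, the (5S,8R,9R,10S) enantiomer of 5 | O=C1CC[C@H]2[C@](C)(O1)CC[C@H]3C(C)(C)CCC[C@]23C
F2 | step 5 | (5R,9R,10R)-15,16-dinorlabd-7-en-13-yne | C#CCC[C@@H]1C(C)=CC[C@@H]2C(C)(C)CCC[C@@]12C
F3 | step 7 | (5R,7S,9S,10R)-7-hydroxy-15,16-dinorlabd-8(17)-en-13-yne | C#CCC[C@@H]1C(=C)[C@@H](O)C[C@@H]2C(C)(C)CCC[C@@]12C
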